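**Retrosynthetic overview**
1. The quinone comes last, from a phenol (Teuber oxidation). The (E)-chloroalkene comes from the enol triflate of an aryl ketone by a stereoconvergent vinylic SN1 reaction, and C9–C11 from a Nozaki–Hiyama–Kishi coupling of the C8=C9 alkenyl triflate with protected o-vanillin.
2. Ring A is closed in one flask by a two-carbon annulation with vinyltriphenylphosphonium bromide: C3–C4 by MHAT radical addition and C1=C2 by intramolecular Wittig olefination.
3. Enabling feature: on ring B the isopropenyl carbon (future C4, whose CH2 becomes the second methyl) sits on C5 and the formyl carbon (future C1) on the adjacent quaternary C10, trans to each other. A tertiary-radical precursor and a non-enolisable aldehyde are thus held 1,4 across the C5–C10 bond, ready to be bridged by two carbons.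
4. Ring B is (R)-carvone: its carbonyl is C9, its methyl-bearing enone carbons are C8/C7, its stereocentre is C5, and its α′ carbon is alkylated twice (CH3, then CH2OH) to give C10.
5. Ring order: ring B (chiral pool), then ring A (step 4), then the aryl ring is attached (step 7) and oxidised to the quinone (step 13).

Key step: step 4

Remark: drimane-type locants are used in the text (decalin C1–C10, C4 = CMe2, C5/C10 = ring fusion, C8 = CHCH3, C9 = alkylidene carbon, C11 = CCl); the enantiomeric purity of commercial (R)-carvone is assumed to carry through.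

**Step 1**
Reactants: 1 (R)-carvone
Product: 3 (5R,6S)-2,6-dimethyl-5-(prop-1-en-2-yl)cyclohex-2-en-1-one (major C6 epimer; both epimers are used), via lithium dienolate 2 (not isolated)
Conditions: LiN(i-Pr)2, THF, −78 °C; MeI, −78 → 0 °C
Reagents that add atoms: iodomethane, CI
Why: Kinetic α′-deprotonation of the enone and SN2 methylation (enolate alkylation); the new centre should form mainly trans to the isopropenyl group but is erased in step 2, so its configuration is immaterial.

**Step 2**
Reactants: 3 (5R,6S)-2,6-dimethyl-5-(prop-1-en-2-yl)cyclohex-2-en-1-one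
Product: 5 (5S,6R)-6-(hydroxymethyl)-2,6-dimethyl-5-(prop-1-en-2-yl)cyclohex-2-en-1-one, via lithium dienolate 4 (not isolated)
Conditions: LiN(i-Pr)2, THF, −78 °C; CH2O (gas, from cracked paraformaldehyde), −78 °C; AcOH quench
Reagents that add atoms: formaldehyde, C=O
Why: Regeneration of the cross-conjugated dienolate and crossed aldol addition to formaldehyde (enolate hydroxymethylation); the electrophile should enter anti to the neighbouring isopropenyl group, which sets quaternary C10 with CH2OH trans and CH3 cis to it.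

**Step 3**
Reactants: 5 (5S,6R)-6-(hydroxymethyl)-2,6-dimethyl-5-(prop-1-en-2-yl)cyclohex-2-en-1-one
Product: 6 (1R,6S)-1,3-dimethyl-2-oxo-6-(prop-1-en-2-yl)cyclohex-3-ene-1-carbaldehyde
Conditions: Dess–Martin periodinane, CH2Cl2, rt
Reagents that add atoms: none
Why: Dess–Martin oxidation of the neopentyl primary alcohol under non-basic conditions should avoid retro-aldol loss of formaldehyde; the aldehyde has no α-hydrogen and cannot epimerise.

**Step 4**
Reactants: 6 (1R,6S)-1,3-dimethyl-2-oxo-6-(prop-1-en-2-yl)cyclohex-3-ene-1-carbaldehyde; 7 vinyltriphenylphosphonium bromide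
Product: 10 (4aS,8aS)-2,5,5,8a-tetramethyl-4a,5,6,8a-tetrahydronaphthalen-1(4H)-one, via phosphonium bromide 8 (not isolated), via phosphonium ylide 9 (not isolated)
Conditions: Fe(acac)3 (30 mol %), PhSiH3, 7 (3 equiv), EtOH/THF, 40 °C; evaporate; KOt-Bu, THF, 0 °C → rt (same flask)
Reagents that add atoms: none
Why: Proposed new method: the iron hydride formed from Fe(acac)3 and PhSiH3 transfers a hydrogen atom to the CH2 of the isopropenyl group (MHAT) to give the tertiary C4 radical, which adds to the terminus of 7 (C3–C4, Giese addition); the α-phosphonio radical is reduced by divalent iron to ylide 9, parked in ethanol as salt 8, and KOt-Bu then drives the intramolecular Wittig reaction of ylide carbon C2 with the C1 aldehyde (C1=C2). The closest known reaction types are iron-hydride MHAT conjugate additions of alkene-derived tertiary radicals, their aldol-terminated radical–polar crossover annulations, the photoredox radical addition to vinylphosphonium salts that ends in a Wittig olefination, and anionic vinylphosphonium annulations. Ring A closes as a six-membered ring by Wittig olefination (6-exo attack of the ylide carbon on the formyl group), and the cis C1=C2 alkene is the only one the ring allows. No stereocentre is created: the trans ring fusion is already fixed by C5 and C10 (step 2), whose trans C4 and C1 arms are gauche and can reach each other. The step needs hydrogen-atom transfer to the 1,1-disubstituted alkene and not to the enone (electron-poor, and out of reach of the C4 radical), and olefination of the aldehyde and not of the hindered conjugated C9 ketone; the aldehyde cannot enolise because C10 is quaternary.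

**Step 5**
Reactants: 10 (4aS,8aS)-2,5,5,8a-tetramethyl-4a,5,6,8a-tetrahydronaphthalen-1(4H)-one
Product: 12 (4aS,8aS)-2,5,5,8a-tetramethyl-3,4,4a,5,6,8a-hexahydronaphthalen-1-yl trifluoromethanesulfonate, via lithium enolate 11 (not isolated)
Conditions: LiBH(s-Bu)3, THF, −78 °C; PhNTf2, −78 → 0 °C
Reagents that add atoms: N-phenylbis(trifluoromethanesulfonimide), O=S(=O)(N(c1ccccc1)S(=O)(=O)C(F)(F)F)C(F)(F)F
Why: Conjugate hydride addition to the unsubstituted β-carbon C7 (1,2-attack is blocked by quaternary C10) should give the C8=C9 enolate regiospecifically, which is O-sulfonylated (reductive triflation); no stereocentre is formed.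

**Step 6**
Reactants: 13 2-hydroxy-3-methoxybenzaldehyde (o-vanillin)
Product: 14 2-[(tert-butyldimethylsilyl)oxy]-3-methoxybenzaldehyde
Conditions: TBSCl, imidazole, DMF, rt
Reagents that add atoms: tert-butyldimethylsilyl chloride, CC(C)(C)[Si](C)(C)Cl
Why: Standard silylation of the phenol masks it for the organometallic and base steps and leaves a fluoride-labile group for the end.

**Step 7**
Reactants: 12 (4aS,8aS)-2,5,5,8a-tetramethyl-3,4,4a,5,6,8a-hexahydronaphthalen-1-yl trifluoromethanesulfonate; 14 2-[(tert-butyldimethylsilyl)oxy]-3-methoxybenzaldehyde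
Product: 15 {2-[(tert-butyldimethylsilyl)oxy]-3-methoxyphenyl}[(4aS,8aS)-2,5,5,8a-tetramethyl-3,4,4a,5,6,8a-hexahydronaphthalen-1-yl]methanol (both carbinol epimers)
Conditions: CrCl2 (4 equiv), NiCl2 (2 mol %), DMF, rt
Reagents that add atoms: none
Why: Nozaki–Hiyama–Kishi coupling (nickel-catalysed activation of the hindered alkenyl triflate, transmetalation to chromium, addition to the aldehyde) should form C9–C11; the carbinol centre forms without control and is removed in step 9.

**Step 8**
Reactants: 15 {2-[(tert-butyldimethylsilyl)oxy]-3-methoxyphenyl}[(4aS,8aS)-2,5,5,8a-tetramethyl-3,4,4a,5,6,8a-hexahydronaphthalen-1-yl]methanol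
Product: 16 {2-[(tert-butyldimethylsilyl)oxy]-3-methoxyphenyl}[(1S,2S,4aS,8aS)-2,5,5,8a-tetramethyldecahydronaphthalen-1-yl]methanol (both carbinol epimers)
Conditions: H2 (10 bar), [Ir(cod)(PCy3)(py)]PF6 (10 mol %), CH2Cl2, rt
Reagents that add atoms: none
Why: Hydroxyl-directed homogeneous hydrogenation should reduce the disubstituted C1=C2 bond and, anchored by the carbinol OH, the tetrasubstituted C8=C9 bond; H2 adds cis from the α face because the β face is shielded by the axial C10 methyl, which sets C8 (β-methyl) and C9.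

**Step 9**
Reactants: 16 {2-[(tert-butyldimethylsilyl)oxy]-3-methoxyphenyl}[(1S,2S,4aS,8aS)-2,5,5,8a-tetramethyldecahydronaphthalen-1-yl]methanol
Product: 17 {2-[(tert-butyldimethylsilyl)oxy]-3-methoxyphenyl}[(1S,2S,4aS,8aS)-2,5,5,8a-tetramethyldecahydronaphthalen-1-yl]methanone
Conditions: Dess–Martin periodinane, CH2Cl2, rt
Reagents that add atoms: none
Why: Dess–Martin oxidation of the secondary benzylic alcohol converges both carbinol epimers to one aryl ketone; the equatorial C9 aroyl group is the stable epimer and C8 is not acidic.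

**Step 10**
Reactants: 17 {2-[(tert-butyldimethylsilyl)oxy]-3-methoxyphenyl}[(1S,2S,4aS,8aS)-2,5,5,8a-tetramethyldecahydronaphthalen-1-yl]methanone
Product: 19 {2-[(tert-butyldimethylsilyl)oxy]-3-methoxyphenyl}[(2S,4aS,8aS)-2,5,5,8a-tetramethyloctahydronaphthalen-1(2H)-ylidene]methyl trifluoromethanesulfonate (E/Z mixture), via potassium enolate 18 (not isolated)
Conditions: KN(SiMe3)2, THF, −78 → 0 °C; PhNTf2
Reagents that add atoms: N-phenylbis(trifluoromethanesulfonimide), O=S(=O)(N(c1ccccc1)S(=O)(=O)C(F)(F)F)C(F)(F)F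
Why: Deprotonation at C9, the only enolisable position of the aryl ketone, and O-triflation (enol triflate formation); both alkene isomers are carried on because step 11 is stereoconvergent.

**Step 11**
Reactants: 19 {2-[(tert-butyldimethylsilyl)oxy]-3-methoxyphenyl}[(2S,4aS,8aS)-2,5,5,8a-tetramethyloctahydronaphthalen-1(2H)-ylidene]methyl trifluoromethanesulfonate
Product: 20 tert-butyl(2-{(E)-chloro[(2S,4aS,8aS)-2,5,5,8a-tetramethyloctahydronaphthalen-1(2H)-ylidene]methyl}-6-methoxyphenoxy)dimethylsilane
Conditions: n-Bu4NCl, 2,6-di-tert-butylpyridine, (CF3)2CHOH/CH2Cl2, 40 °C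
Reagents that add atoms: tetrabutylammonium chloride, CCCC[N+](CCCC)(CCCC)CCCC.[Cl-]
Why: Vinylic SN1 substitution: in the ionising, non-nucleophilic solvent both triflate isomers should ionise to the same linear α-aryl vinyl cation (aryl ring already perpendicular to the alkene plane, ortho-silyloxy donor), and chloride should add in the alkene plane from the side of the C8 methine and not of quaternary C10, which gives the E alkene with Cl cis to C8.

**Step 12**
Reactants: 20 tert-butyl(2-{(E)-chloro[(2S,4aS,8aS)-2,5,5,8a-tetramethyloctahydronaphthalen-1(2H)-ylidene]methyl}-6-methoxyphenoxy)dimethylsilane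
Product: 21 2-{(E)-chloro[(2S,4aS,8aS)-2,5,5,8a-tetramethyloctahydronaphthalen-1(2H)-ylidene]methyl}-6-methoxyphenol
Conditions: n-Bu4NF, AcOH, THF, 0 °C
Reagents that add atoms: none
Why: Fluoride-mediated cleavage of the aryl silyl ether, buffered with acetic acid; the tetrasubstituted chloroalkene is inert to these conditions.

**Step 13**
Reactants: 21 2-{(E)-chloro[(2S,4aS,8aS)-2,5,5,8a-tetramethyloctahydronaphthalen-1(2H)-ylidene]methyl}-6-methoxyphenol
Product: 22 2-{(E)-chloro[(2S,4aS,8aS)-2,5,5,8a-tetramethyloctahydronaphthalen-1(2H)-ylidene]methyl}-6-methoxycyclohexa-2,5-diene-1,4-dione (CNP0249629.1)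
Conditions: (KSO3)2NO, KH2PO4, acetone/H2O, rt
Reagents that add atoms: potassium nitrosodisulfonate (Fremy's salt), [K+].[K+].[O]N(S(=O)(=O)[O-])S(=O)(=O)[O-]
Why: Teuber oxidation: the nitroxyl radical should oxidise the phenol at its free para position to the 1,4-benzoquinone, leaving the methoxy group and the chloroalkene untouched.

**Compound list**
1 | (R)-carvone, (5R)-2-methyl-5-(prop-1-en-2-yl)cyclohex-2-en-1-one | CC1=CC[C@@H](C(C)=C)CC1=O | starting material
2 | lithium α′-dienolate of 1 | CC1=CC[C@@H](C(C)=C)C=C1O[Li] | intermediate (not isolated)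
3 | (5R,6S)-2,6-dimethyl-5-(prop-1-en-2-yl)cyclohex-2-en-1-one | CC1=CC[C@@H](C(C)=C)[C@H](C)C1=O | intermediate
4 | lithium dienolate of 3 | CC1=CC[C@@H](C(C)=C)C(C)=C1O[Li] | intermediate (not isolated)
5 | (5S,6R)-6-(hydroxymethyl)-2,6-dimethyl-5-(prop-1-en-2-yl)cyclohex-2-en-1-one | CC1=CC[C@@H](C(C)=C)[C@](C)(CO)C1=O | intermediate
6 | (1R,6S)-1,3-dimethyl-2-oxo-6-(prop-1-en-2-yl)cyclohex-3-ene-1-carbaldehyde | CC1=CC[C@@H](C(C)=C)[C@](C)(C=O)C1=O | intermediate
7 | vinyltriphenylphosphonium bromide | C=C[P+](c1ccccc1)(c1ccccc1)c1ccccc1.[Br-] | starting material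
8 | {3-[(1S,2R)-2-formyl-2,4-dimethyl-3-oxocyclohex-4-en-1-yl]-3-methylbutyl}triphenylphosphonium bromide | CC1=CC[C@@H](C(C)(C)CC[P+](c2ccccc2)(c2ccccc2)c2ccccc2)[C@](C)(C=O)C1=O.[Br-] | intermediate (not isolated)
9 | phosphonium ylide of 8 | CC1=CC[C@@H](C(C)(C)CC=P(c2ccccc2)(c2ccccc2)c2ccccc2)[C@](C)(C=O)C1=O | intermediate (not isolated)
10 | (4aS,8aS)-2,5,5,8a-tetramethyl-4a,5,6,8a-tetrahydronaphthalen-1(4H)-one | CC1=CC[C@H]2C(C)(C)CC=C[C@]2(C)C1=O | intermediate
11 | lithium (4aS,8aS)-2,5,5,8a-tetramethyl-3,4,4a,5,6,8a-hexahydronaphthalen-1-olate | CC1=C(O[Li])[C@@]2(C)C=CCC(C)(C)[C@@H]2CC1 | intermediate (not isolated)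
12 | (4aS,8aS)-2,5,5,8a-tetramethyl-3,4,4a,5,6,8a-hexahydronaphthalen-1-yl trifluoromethanesulfonate | CC1=C(OS(=O)(=O)C(F)(F)F)[C@@]2(C)C=CCC(C)(C)[C@@H]2CC1 | intermediate
13 | 2-hydroxy-3-methoxybenzaldehyde (o-vanillin) | COc1cccc(C=O)c1O | starting material
14 | 2-[(tert-butyldimethylsilyl)oxy]-3-methoxybenzaldehyde | COc1cccc(C=O)c1O[Si](C)(C)C(C)(C)C | intermediate
15 | {2-[(tert-butyldimethylsilyl)oxy]-3-methoxyphenyl}[(4aS,8aS)-2,5,5,8a-tetramethyl-3,4,4a,5,6,8a-hexahydronaphthalen-1-yl]methanol (carbinol epimers) | CC1=C(C(O)c2cccc(OC)c2O[Si](C)(C)C(C)(C)C)[C@@]2(C)C=CCC(C)(C)[C@@H]2CC1 | intermediate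
16 | {2-[(tert-butyldimethylsilyl)oxy]-3-methoxyphenyl}[(1S,2S,4aS,8aS)-2,5,5,8a-tetramethyldecahydronaphthalen-1-yl]methanol (carbinol epimers) | C[C@H]1CC[C@H]2C(C)(C)CCC[C@]2(C)[C@H]1C(O)c1cccc(OC)c1O[Si](C)(C)C(C)(C)C | intermediate
17 | {2-[(tert-butyldimethylsilyl)oxy]-3-methoxyphenyl}[(1S,2S,4aS,8aS)-2,5,5,8a-tetramethyldecahydronaphthalen-1-yl]methanone | C[C@H]1CC[C@H]2C(C)(C)CCC[C@]2(C)[C@H]1C(=O)c1cccc(OC)c1O[Si](C)(C)C(C)(C)C | intermediate
18 | potassium enolate of 17 (C9=C11) | C[C@H]1CC[C@H]2C(C)(C)CCC[C@]2(C)C1=C(O[K])c1cccc(OC)c1O[Si](C)(C)C(C)(C)C | intermediate (not isolated)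
19 | {2-[(tert-butyldimethylsilyl)oxy]-3-methoxyphenyl}[(2S,4aS,8aS)-2,5,5,8a-tetramethyloctahydronaphthalen-1(2H)-ylidene]methyl trifluoromethanesulfonate (E/Z mixture; alkene geometry left open) | C[C@H]1CC[C@H]2C(C)(C)CCC[C@]2(C)C1=C(OS(=O)(=O)C(F)(F)F)c1cccc(OC)c1O[Si](C)(C)C(C)(C)C | intermediate
20 | tert-butyl(2-{(E)-chloro[(2S,4aS,8aS)-2,5,5,8a-tetramethyloctahydronaphthalen-1(2H)-ylidene]methyl}-6-methoxyphenoxy)dimethylsilane | COc1cccc(/C(Cl)=C2/[C@@H](C)CC[C@H]3C(C)(C)CCC[C@]23C)c1O[Si](C)(C)C(C)(C)C | intermediate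
21 | 2-{(E)-chloro[(2S,4aS,8aS)-2,5,5,8a-tetramethyloctahydronaphthalen-1(2H)-ylidene]methyl}-6-methoxyphenol | COc1cccc(/C(Cl)=C2/[C@@H](C)CC[C@H]3C(C)(C)CCC[C@]23C)c1O | intermediate
22 | 2-{(E)-chloro[(2S,4aS,8aS)-2,5,5,8a-tetramethyloctahydronaphthalen-1(2H)-ylidene]methyl}-6-methoxycyclohexa-2,5-diene-1,4-dione (CNP0249629.1) | COC1=CC(=O)C=C(/C(Cl)=C2/[C@@H](C)CC[C@H]3C(C)(C)CCC[C@]23C)C1=O | target

**Step count**
Total steps: 13. Longest linear sequence: 12 (steps 1–5 and 7–13; step 6 prepares the aryl aldehyde).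

**Steps most likely to fail**

1. Step 4 (proposed new method). The α-phosphonio radical may be quenched without the ylide ever closing onto the aldehyde, alkoxide may deformylate the β-keto aldehyde (retro-Claisen) faster than the Wittig closure, or the isopropenyl group may simply be hydrogenated. The fallback uses known chemistry and sets out from 6. An iron-hydride MHAT radical–polar crossover annulation with acrolein (Fe(acac)3, PhSiH3, EtOH/(CH2OH)2; Giese addition at C4, then intramolecular aldol of the enolate onto the C1 aldehyde) should give the ring-A β-hydroxy aldehyde F1. Acid-mediated dehydration (p-TsOH, benzene, reflux) should give the conjugated enal F2. Tsuji–Wilkinson decarbonylation (RhCl(PPh3)3, toluene, reflux) removes the formyl carbon and returns to the route at 10.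

2. Step 11. The vinyl cation may be captured from both sides (poor facial selectivity), ionisation may be sluggish, or solvent capture may lead back to ketone 17. The fallback sets out from 17: direct deoxychlorination with (PhO)3P/Cl2 and Et3N (CH2Cl2, −20 °C → reflux) should give the chloroalkene as an E/Z mixture. The E isomer 20 is separated by chromatography from the Z-chloroalkene F3, and F3 is recycled by sensitised photochemical E/Z isomerisation to a photostationary mixture and re-separation. The fallback returns to the route at 20.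

3. Step 8. Hydrogenation of the hindered tetrasubstituted alkene may be incomplete, or hydrogen may be delivered to the wrong face for one carbinol epimer. The fallback sets out from 15: Dess–Martin oxidation should give the tetrasubstituted aryl enone F4. Kinetic γ-deprotonation (LiN(i-Pr)2, HMPA, THF, −78 °C) and α-protonation with AcOH should move the alkene out of conjugation to give the β,γ-unsaturated ketone F5 (C7=C8; its exocyclic C8=CH2 isomer would serve equally). Hydrogenation of this now trisubstituted alkene together with C1=C2 (H2, Pd/C, EtOAc), from the α face opposite the axial C10 methyl, returns to the route at 17.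

**Further compounds**
F1 | step 4 | β-hydroxy aldehyde, ring A closed: (4aS)-1-hydroxy-4,4,7,8a-tetramethyl-8-oxo-1,2,3,4,4a,5,8,8a-octahydronaphthalene-2-carbaldehyde (ring fusion as in 10; mixture at C1 and C2) | CC1=CC[C@H]2C(C)(C)CC(C=O)C(O)[C@]2(C)C1=O
F2 | step 4 | conjugated enal: (4aS,8aS)-4,4,7,8a-tetramethyl-8-oxo-3,4,4a,5,8,8a-hexahydronaphthalene-2-carbaldehyde | CC1=CC[C@H]2C(C)(C)CC(C=O)=C[C@]2(C)C1=O
F3 | step 11 | Z-chloroalkene: tert-butyl(2-{(Z)-chloro[(2S,4aS,8aS)-2,5,5,8a-tetramethyloctahydronaphthalen-1(2H)-ylidene]methyl}-6-methoxyphenoxy)dimethylsilane | COc1cccc(/C(Cl)=C2\[C@@H](C)CC[C@H]3C(C)(C)CCC[C@]23C)c1O[Si](C)(C)C(C)(C)C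
F4 | step 8 | aryl enone: {2-[(tert-butyldimethylsilyl)oxy]-3-methoxyphenyl}[(4aS,8aS)-2,5,5,8a-tetramethyl-3,4,4a,5,6,8a-hexahydronaphthalen-1-yl]methanone | CC1=C(C(=O)c2cccc(OC)c2O[Si](C)(C)C(C)(C)C)[C@@]2(C)C=CCC(C)(C)[C@@H]2CC1
F5 | step 8 | β,γ-unsaturated ketone: {2-[(tert-butyldimethylsilyl)oxy]-3-methoxyphenyl}[(4aS,8aS)-2,5,5,8a-tetramethyl-1,4,4a,5,6,8a-hexahydronaphthalen-1-yl]methanone (C1 epimers) | CC1=CC[C@H]2C(C)(C)CC=C[C@]2(C)C1C(=O)c1cccc(OC)c1O[Si](C)(C)C(C)(C)C
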